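## Structural features

- The target 29 is an unsymmetrical benzil. One carbonyl of the 1,2-dione carries a 4-methoxyphenyl ring, the other sits on C6 of a 2,2-dimethyl-2H-chromene.
- Ring B is the pyran (O1, C2 with two methyl groups, C3=C4). It is fused through C4a and C8a to the benzene ring A.
- Ring A has only one hydrogen (C8). C5 bears a methoxy group, C6 the dione, and C7 a free hydroxyl that is hydrogen-bonded to the C6 carbonyl.
- There is no stereocentre, so every difficulty is regiochemical. The oxygens at C5, C7 and C8a form a phloroglucinol pattern in which each has a different fate (methyl ether, free phenol, pyran oxygen). The two carbon substituents must go to C6 and C4a and not to C8.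
- Fragile groups are the 1,2-dione (base, nucleophiles, hemiketal formation with the C7 hydroxyl), the electron-rich C3=C4 bond (acid, electrophiles, hydrogenation) and the free phenol (oxidants).
- The key step exploits the contiguous triad C5–OMe / C6–acyl / C7–OH. An acyl carbon and a hydroxyl on neighbouring ring atoms, with an alkoxy group on the other flank of the acyl carbon, is the pattern a C6≡C7 aryne leaves when it inserts into the C–O bond of a carboxylic acid.

Chromene numbering (C4a to C8a) is used for the ring A atoms of all intermediates.

## Logic of the disconnections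

**29 to 28.** The O1–C2 bond is cut and the C3=C4 unsaturation is returned to a prenyl side chain on C4a. An ortho-prenyl phenol closes oxidatively to a dimethylchromene, and because O5 is methylated only O8a can close. Ring B disappears and the sensitive chromene exists only in the last step. The oxidant must abstract the benzylic hydride without touching the dione or the C7 phenol.

**28 to 27.** No skeletal bond is cut. The ketone next to the anisyl ring is re-masked as a dioxolane and O8a as a MOM ether. The dione would not survive base, heat and aryl anions, and O8a must stay distinguishable from O7. One acid treatment has to remove both groups without protonating the prenyl alkene.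

**27 to 25.** The C4a–C1' bond of the prenyl group is cut and the prenyl unit is returned to O7. C4a is para to O7, and a para-Claisen–Cope sequence delivers an O-allyl group to exactly that carbon. This settles the C4a/C8 question without a blocking group and turns C-prenylation into O-alkylation. The dienone 26 must undergo the Cope shift faster than it enolises.

**25 to 23 and 24.** The O7–C1' bond is cut. The forward step only needs O-alkylation of a hindered, chelated phenol.

**23 to 16 and 20.** The C6–C(=O) bond and the C7–O bond are cut together. This splits the molecule into two halves of similar size and creates the acyl/hydroxyl/methoxy pattern in one operation. The oxygen nucleophile must add to C7 only. The C6 anion must find the acyl carbon before it finds a proton, so 20 is used as its caesium salt 21. The ketone must stay masked so that the ester carbonyl is the only electrophile in reach.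

**20 to 19, then to 17 and 18.** The ester C–O bond and the two ketal C–O bonds are cut. This leads to a purchasable keto ester and a diol. Ester hydrolysis must leave the ketal intact.

**16 to 13.** The O–S bond is cut and the triflate is returned to a carbamate-protected phenol. The carbamate is both the directing group of the earlier silylation and a phenol protecting group. It must come off under conditions that spare the aryl–silicon bond; 15 is the transient phenol.

**13 to 10.** The O–CH2 bond of the MOM ether is cut and O8a is returned to a TIPS ether. The group needed at O8a during lithiation (bulky, non-coordinating) is not the group needed in the fluoride step (fluoride-stable, acid-labile). The exchange must spare the carbamate and the C6–Si bond; 12 is the transient phenoxide.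

**10 to 5.** The C6–Si bond is cut. The proton between the carbamate and the methoxy group is the most acidic ring proton of 5, so directed metalation gives the silane without a halogen. Lithiation must avoid the position next to the silyl ether, and the carbamate must not migrate.

**5 to 3 and 4, then to 1 and 2.** The carbamate C–O bond and the Si–O bond are cut. This leads to the symmetric diol 1, whose two hydroxyls are told apart by mono-silylation.

## Other disconnections considered

**Alternative 1:** Ring A is cut at C5–C6, C7–C8 and C4a–C5. This leads to the dihydropyranyl diazo ketone A1 and benzyl ethynyl ether A2.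

- Forward key step: light triggers a Wolff rearrangement of A1 to a vinylketene. [2+2] addition of A2, four-electron opening of the cyclobutenone and six-electron closure of the dienylketene (a Danheiser-type benzannulation) should give the chromanol A3.
- In its favour: all three ring A oxygens are differentiated by construction (free C5 hydroxyl, benzyl ether at C7, ring oxygen at C8a). No statistical protection or protecting-group exchange is needed, and on this point it is better than the chosen plan. The saturated ring B of A3 tolerates hydrogenolysis and Lewis acids.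
- Against it here: A3 has neither the C6 acyl group nor the C3=C4 double bond. The aroylformyl unit would have to be introduced later at C6 in competition with C8, since both carbons lie between two oxygens. A1 needs several steps, including a diazo transfer next to an enol ether, and the sequence is photochemical.
- Comparison: the chosen plan fixes the C6 acyl and the C7 hydroxyl in one bond-forming event. The alternative builds the ring elegantly but postpones exactly that problem. Mechanistically it is a four-stage pericyclic cascade against an addition and acyl transfer. In step count it is expected to be about equal or slightly longer, and it is less convergent.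

**Alternative 2:** Ring A is cut at C4a–C8a and C6–C7. This leads to the prenylated β-methoxy enoate A4 and malonyl dichloride A5.

- Forward key step: the dienolate of A4 is acylated at its γ-carbon and then at its α-carbon. Aromatisation should give the benzoate A6.
- In its favour: the prenyl group is at C4a from the start, with no regiochemical question. On this point it is better than the para-Claisen–Cope step of the chosen plan. The C5 methyl ether is also in place, and ring A comes from acyclic material in one step without an aryne precursor.
- Against it here: C6 arrives as a methyl ester. Turning a doubly ortho-substituted, chelated ester into the aryl 1,2-dione needs several redox and C–C steps. Double C-acylation with A5 competes with O-acylation and pyranone formation.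
- Comparison: it is equal on stereochemistry (none) and better on prenyl placement and on the number of steps to the aromatic core. It is weaker where the chosen plan is strongest, namely installing the whole dione carbon skeleton at the right oxidation level in the key step. The total step count could be similar, with two uncertain transformations instead of one.

**Alternative 3:** Ring B is cut at C3–C4 and O1–C2. This leads to the symmetric aldehyde A7 and the alkenylboronic acid A8.

- Forward key step: with a catalytic secondary amine the iminium of A7 accepts the alkenyl group from the phenol-bound boronate (Petasis-type). Loss of the amine gives an ortho-quinone methide, and oxa-six-electron closure should give the chromenol A9.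
- In its favour: either ortho hydroxyl of A7 gives the same product, so ring closure is unambiguous; this is equal to the control the C5 methyl ether gives in the chosen plan. The C3=C4 bond is formed at the right oxidation level without a late oxidant, which is better than the chosen plan. The heterocycle is reached in very few steps.
- Against it here: A9 lacks the C6 acyl group. After O-methylation the aroylformyl unit must enter at C6 and not at C8, by metalation or Friedel–Crafts chemistry, on an acid-sensitive chromene. The doubly chelated, electron-rich aldehyde may also react sluggishly.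
- Comparison: it is shorter on paper if the late acylation were selective, and it is mechanistically simple. Structurally it leaves the C5/C6/C7 relation unsolved, which the aryne insertion of the chosen plan sets by construction.

Key step: step 8

**Remarks on the design**

- The positions in 16, 20 and 23 were checked against 29 and need no correction: silicon lies between triflate and methoxy, and the MOM ether is para to silicon.
- Acid 20 is converted into its caesium salt 21 before the aryne is released, so that no acidic proton is present.
- The silyl-to-MOM exchange and the carbamate-to-triflate exchange are each run in one flask.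
- Assumption: the ethyl ester 17 of the keto acid is an article of commerce, so no esterification is needed.

## Route

Step 1
Reactants: 1 5-methoxybenzene-1,3-diol; 2 chlorotri(propan-2-yl)silane
Product: 3 3-methoxy-5-{[tri(propan-2-yl)silyl]oxy}phenol
Conditions: 1 (2 equiv), TIPSCl (1 equiv), imidazole (1.2 equiv), DMF, 0 °C → rt
Reagents that add atoms: chlorotri(propan-2-yl)silane 2, CC(C)[Si](Cl)(C(C)C)C(C)C
Why: Silylation of one of two equivalent phenols; the excess of diol keeps bis-silylation low, and the bulky TIPS ether later screens both of its ortho positions against lithiation.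

Step 2
Reactants: 3 3-methoxy-5-{[tri(propan-2-yl)silyl]oxy}phenol; 4 2-isocyanatopropane
Product: 5 3-methoxy-5-{[tri(propan-2-yl)silyl]oxy}phenyl propan-2-ylcarbamate
Conditions: iPrNCO (1.3 equiv), Et3N (0.2 equiv), CH2Cl2, rt
Reagents that add atoms: 2-isocyanatopropane 4, CC(C)N=C=O
Why: Amine-catalysed addition of the phenol to the isocyanate (carbamoylation) gives an N–H carbamate that directs metalation and can later be removed by E1cB elimination.

Step 3
Reactants: 5 3-methoxy-5-{[tri(propan-2-yl)silyl]oxy}phenyl propan-2-ylcarbamate; 6 tert-butyl(dimethyl)silyl trifluoromethanesulfonate; 7 chlorotrimethylsilane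
Product: 10 3-methoxy-5-{[tri(propan-2-yl)silyl]oxy}-2-(trimethylsilyl)phenyl propan-2-ylcarbamate, via N-silyl carbamate 8 (not isolated), via doubly silylated carbamate 9 (not isolated)
Conditions: TBSOTf (1.1 equiv), TMEDA (1.1 equiv), Et2O, 0 °C → rt; TMEDA (2 equiv), n-BuLi (2.2 equiv), −78 °C; TMSCl (3 equiv), −78 °C → rt; aq NaHSO4
Reagents that add atoms: chlorotrimethylsilane 7, C[Si](C)(C)Cl; tert-butyl(dimethyl)silyl trifluoromethanesulfonate 6, CC(C)(C)[Si](C)(C)OS(=O)(=O)C(F)(F)F (its silyl group is present only in 8 and 9 and is lost at work-up)
Why: Directed ortho-metalation: N-silylation in the flask blocks the acidic N–H, n-BuLi/TMEDA removes the proton between the carbamate and the methoxy group (two cooperating directors, while the other ortho position is screened by the TIPS ether), and TMSCl traps the aryllithium at −78 °C before an anionic Fries shift can occur. Aqueous NaHSO4 cleaves the N–Si bond.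

Step 4
Reactants: 10 3-methoxy-5-{[tri(propan-2-yl)silyl]oxy}-2-(trimethylsilyl)phenyl propan-2-ylcarbamate; 11 chloro(methoxy)methane
Product: 13 3-methoxy-5-(methoxymethoxy)-2-(trimethylsilyl)phenyl propan-2-ylcarbamate, via desilylated phenoxide 12 (not isolated)
Conditions: TBAF (1.05 equiv), THF, 0 °C; then MOMCl (1.5 equiv), 0 °C → rt
Reagents that add atoms: chloro(methoxy)methane 11, COCCl
Why: Fluoride cleaves the aryl O–Si bond much faster than the hindered aryl C–Si bond, and the tetrabutylammonium phenoxide is alkylated in the same flask (Williamson-type acetal formation). The exchange is needed because a silyl ether would not survive the fluoride of step 8, whereas the MOM ether does and is acid-labile at the end.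

Step 5
Reactants: 13 3-methoxy-5-(methoxymethoxy)-2-(trimethylsilyl)phenyl propan-2-ylcarbamate; 14 1,1,1-trifluoro-N-phenyl-N-[(trifluoromethyl)sulfonyl]methanesulfonamide
Product: 16 3-methoxy-5-(methoxymethoxy)-2-(trimethylsilyl)phenyl trifluoromethanesulfonate, via silylphenol 15 (not isolated)
Conditions: Et2NH (1.5 equiv), DBU (1.5 equiv), MeCN, 40 °C; then PhNTf2 (1.5 equiv), rt
Reagents that add atoms: 1,1,1-trifluoro-N-phenyl-N-[(trifluoromethyl)sulfonyl]methanesulfonamide 14, O=S(=O)(N(c1ccccc1)S(=O)(=O)C(F)(F)F)C(F)(F)F
Why: DBU deprotonates the carbamate N–H and E1cB elimination releases the phenoxide and the isocyanate, which Et2NH scavenges as a urea. The phenoxide is triflated by the mild triflyl donor without protodesilylation or loss of the MOM ether.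

Step 6
Reactants: 17 ethyl 2-(4-methoxyphenyl)-2-oxoacetate; 18 ethane-1,2-diol
Product: 19 ethyl 2-(4-methoxyphenyl)-1,3-dioxolane-2-carboxylate
Conditions: HOCH2CH2OH (5 equiv), TsOH·H2O (0.1 equiv), toluene, reflux, Dean–Stark trap
Reagents that add atoms: ethane-1,2-diol 18, OCCO
Why: Acid-catalysed ketalisation with azeotropic removal of water; the ketone is activated by the neighbouring ester, and any transesterification by the diol is harmless because step 7 hydrolyses the ester.

Step 7
Reactants: 19 ethyl 2-(4-methoxyphenyl)-1,3-dioxolane-2-carboxylate
Product: 20 2-(4-methoxyphenyl)-1,3-dioxolane-2-carboxylic acid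
Conditions: LiOH·H2O (3 equiv), THF/H2O, rt → 40 °C; then 1 M HCl to pH 3, 0 °C
Reagents that add atoms: lithium hydroxide, [Li+].[OH-]
Why: Saponification of an inductively activated ester; the dioxolane is stable to base, and cold, brief acidification to pH 3 frees the acid without opening the ketal.

Step 8
Reactants: 16 3-methoxy-5-(methoxymethoxy)-2-(trimethylsilyl)phenyl trifluoromethanesulfonate; 20 2-(4-methoxyphenyl)-1,3-dioxolane-2-carboxylic acid
Product: 23 [2-hydroxy-6-methoxy-4-(methoxymethoxy)phenyl][2-(4-methoxyphenyl)-1,3-dioxolan-2-yl]methanone, via caesium carboxylate 21 (not isolated), via aryne 22 (not isolated)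
Conditions: 20 (1.5 equiv), Cs2CO3 (0.75 equiv), MeOH, rt, evaporate and dry; then 16 (1 equiv), CsF (3 equiv), THF, 125 °C, sealed tube; aq NH4Cl
Reagents that add atoms: none
Why: Fluoride attacks the silicon of 16 and the triflate leaves, giving the C6≡C7 aryne 22. The carboxylate oxygen of 21 adds to C7, the aryne carbon remote from the methoxy group, because the C5 methoxy group polarises the aryne so that the negative charge develops at C6, where it is stabilised inductively; the MOM ether at C8a is meta to C7 and has little influence. The C6 aryl anion then attacks the carbonyl of the aryl ester just formed through a four-membered transition state (4-exo-trig), and collapse of this adduct breaks the acyl C–O bond, leaving the ketone on C6 and a caesium phenoxide on C7. No ring survives and no stereocentre is formed. The closest known reaction type is the insertion of arynes into the C–O bond of carboxylic acids to give ortho-hydroxyaryl ketones under CsF in hot THF. Acyl transfer must win over protonation of the C6 anion; this is secured by using the caesium salt (no O–H), by the absence of α-hydrogens in 21 and by the dioxolane, which leaves the ester carbonyl as the only electrophile within reach. The excess of carboxylate keeps the product phenoxide, which is chelated and hindered, from competing for the aryne.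

Step 9
Reactants: 23 [2-hydroxy-6-methoxy-4-(methoxymethoxy)phenyl][2-(4-methoxyphenyl)-1,3-dioxolan-2-yl]methanone; 24 1-bromo-3-methylbut-2-ene
Product: 25 [2-methoxy-4-(methoxymethoxy)-6-[(3-methylbut-2-en-1-yl)oxy]phenyl][2-(4-methoxyphenyl)-1,3-dioxolan-2-yl]methanone
Conditions: prenyl bromide (1.5 equiv), K2CO3 (2 equiv), DMF, rt → 40 °C
Reagents that add atoms: 1-bromo-3-methylbut-2-ene 24, CC(C)=CCBr
Why: Williamson etherification of the only free phenol with a reactive allylic bromide; the ketal and the MOM ether are inert to carbonate.

Step 10
Reactants: 25 [2-methoxy-4-(methoxymethoxy)-6-[(3-methylbut-2-en-1-yl)oxy]phenyl][2-(4-methoxyphenyl)-1,3-dioxolan-2-yl]methanone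
Product: 27 [6-hydroxy-2-methoxy-4-(methoxymethoxy)-3-(3-methylbut-2-en-1-yl)phenyl][2-(4-methoxyphenyl)-1,3-dioxolan-2-yl]methanone, via ortho-dienone 26 (not isolated)
Conditions: PhNEt2, 190 °C, argon, sealed tube
Reagents that add atoms: none
Why: Aromatic para-Claisen–Cope rearrangement: a [3,3] shift from O7 to C8 gives dienone 26 carrying a 1,1-dimethylallyl group wedged between two oxygen-bearing carbons, and a second [3,3] (Cope) shift relieves this crowding and delivers a normal prenyl group to C4a, para to O7, after which the ring re-aromatises. A first shift to the acyl-bearing C6 would give a dienone that cannot enolise and leads to the same carbon, so both ortho pathways converge on C4a; the reaction type is established for 2-prenyloxy-4,6-dialkoxyaryl ketones.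

Step 11
Reactants: 27 [6-hydroxy-2-methoxy-4-(methoxymethoxy)-3-(3-methylbut-2-en-1-yl)phenyl][2-(4-methoxyphenyl)-1,3-dioxolan-2-yl]methanone
Product: 28 1-[4,6-dihydroxy-2-methoxy-3-(3-methylbut-2-en-1-yl)phenyl]-2-(4-methoxyphenyl)ethane-1,2-dione
Conditions: 3 M aq HCl, MeOH/THF, 45 °C
Reagents that add atoms: water, O
Why: Acid-catalysed hydrolysis of the MOM acetal and of the dioxolane, whose oxocarbenium ion is stabilised by the 4-methoxyphenyl group; moderate acid strength and temperature are chosen so that the trisubstituted alkene is not protonated.

Step 12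
Reactants: 28 1-[4,6-dihydroxy-2-methoxy-3-(3-methylbut-2-en-1-yl)phenyl]-2-(4-methoxyphenyl)ethane-1,2-dione
Product: 29 1-(7-hydroxy-5-methoxy-2,2-dimethyl-2H-chromen-6-yl)-2-(4-methoxyphenyl)ethane-1,2-dione
Conditions: DDQ (1.2 equiv), 1,4-dioxane, 80 °C
Reagents that add atoms: none
Why: DDQ oxidative cyclisation of an ortho-prenyl phenol: hydride abstraction from the benzylic CH2 on C4a gives an ortho-quinone methide conjugated with the alkene, and oxa-six-electron electrocyclisation through O8a closes the pyran. O5 is methylated and cannot compete, and the dione and the chelated C7 phenol are inert to the quinone.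

## Compound list

1 | 5-methoxybenzene-1,3-diol | COc1cc(O)cc(O)c1 | starting material
2 | chlorotri(propan-2-yl)silane | CC(C)[Si](Cl)(C(C)C)C(C)C | starting material
3 | 3-methoxy-5-{[tri(propan-2-yl)silyl]oxy}phenol | COc1cc(O)cc(O[Si](C(C)C)(C(C)C)C(C)C)c1 | intermediate
4 | 2-isocyanatopropane | CC(C)N=C=O | starting material
5 | 3-methoxy-5-{[tri(propan-2-yl)silyl]oxy}phenyl propan-2-ylcarbamate | COc1cc(OC(=O)NC(C)C)cc(O[Si](C(C)C)(C(C)C)C(C)C)c1 | intermediate
6 | tert-butyl(dimethyl)silyl trifluoromethanesulfonate | CC(C)(C)[Si](C)(C)OS(=O)(=O)C(F)(F)F | starting material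
7 | chlorotrimethylsilane | C[Si](C)(C)Cl | starting material
8 | 3-methoxy-5-{[tri(propan-2-yl)silyl]oxy}phenyl [tert-butyl(dimethyl)silyl](propan-2-yl)carbamate (not isolated) | COc1cc(OC(=O)N(C(C)C)[Si](C)(C)C(C)(C)C)cc(O[Si](C(C)C)(C(C)C)C(C)C)c1 | intermediate
9 | 3-methoxy-5-{[tri(propan-2-yl)silyl]oxy}-2-(trimethylsilyl)phenyl [tert-butyl(dimethyl)silyl](propan-2-yl)carbamate (not isolated) | COc1cc(O[Si](C(C)C)(C(C)C)C(C)C)cc(OC(=O)N(C(C)C)[Si](C)(C)C(C)(C)C)c1[Si](C)(C)C | intermediate
10 | 3-methoxy-5-{[tri(propan-2-yl)silyl]oxy}-2-(trimethylsilyl)phenyl propan-2-ylcarbamate | COc1cc(O[Si](C(C)C)(C(C)C)C(C)C)cc(OC(=O)NC(C)C)c1[Si](C)(C)C | intermediate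
11 | chloro(methoxy)methane | COCCl | starting material
12 | 5-hydroxy-3-methoxy-2-(trimethylsilyl)phenyl propan-2-ylcarbamate, present as its tetrabutylammonium phenoxide (not isolated) | COc1cc(O)cc(OC(=O)NC(C)C)c1[Si](C)(C)C | intermediate
13 | 3-methoxy-5-(methoxymethoxy)-2-(trimethylsilyl)phenyl propan-2-ylcarbamate | COCOc1cc(OC)c([Si](C)(C)C)c(OC(=O)NC(C)C)c1 | intermediate
14 | 1,1,1-trifluoro-N-phenyl-N-[(trifluoromethyl)sulfonyl]methanesulfonamide | O=S(=O)(N(c1ccccc1)S(=O)(=O)C(F)(F)F)C(F)(F)F | starting material
15 | 3-methoxy-5-(methoxymethoxy)-2-(trimethylsilyl)phenol, present as its phenoxide (not isolated) | COCOc1cc(OC)c([Si](C)(C)C)c(O)c1 | intermediate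
16 | 3-methoxy-5-(methoxymethoxy)-2-(trimethylsilyl)phenyl trifluoromethanesulfonate | COCOc1cc(OC)c([Si](C)(C)C)c(OS(=O)(=O)C(F)(F)F)c1 | intermediate
17 | ethyl 2-(4-methoxyphenyl)-2-oxoacetate | CCOC(=O)C(=O)c1ccc(OC)cc1 | starting material
18 | ethane-1,2-diol | OCCO | starting material
19 | ethyl 2-(4-methoxyphenyl)-1,3-dioxolane-2-carboxylate | CCOC(=O)C1(c2ccc(OC)cc2)OCCO1 | intermediate
20 | 2-(4-methoxyphenyl)-1,3-dioxolane-2-carboxylic acid | COc1ccc(C2(C(=O)O)OCCO2)cc1 | intermediate
21 | caesium 2-(4-methoxyphenyl)-1,3-dioxolane-2-carboxylate (not isolated) | COc1ccc(C2(C(=O)[O-])OCCO2)cc1.[Cs+] | intermediate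
22 | 3-methoxy-5-(methoxymethoxy)benzyne (1,2-didehydro-3-methoxy-5-(methoxymethoxy)benzene, not isolated) | COCOC1=CC#CC(OC)=C1 | intermediate
23 | [2-hydroxy-6-methoxy-4-(methoxymethoxy)phenyl][2-(4-methoxyphenyl)-1,3-dioxolan-2-yl]methanone | COc1ccc(C2(C(=O)c3c(O)cc(OCOC)cc3OC)OCCO2)cc1 | intermediate
24 | 1-bromo-3-methylbut-2-ene | CC(C)=CCBr | starting material
25 | [2-methoxy-4-(methoxymethoxy)-6-[(3-methylbut-2-en-1-yl)oxy]phenyl][2-(4-methoxyphenyl)-1,3-dioxolan-2-yl]methanone | COc1ccc(C2(C(=O)c3c(OCC=C(C)C)cc(OCOC)cc3OC)OCCO2)cc1 | intermediate
26 | 3-methoxy-5-(methoxymethoxy)-2-[2-(4-methoxyphenyl)-1,3-dioxolane-2-carbonyl]-6-(2-methylbut-3-en-2-yl)cyclohexa-2,4-dien-1-one (racemic, not isolated) | COc1ccc(C2(C(=O)C3=C(OC)C=C(OCOC)C(C(C)(C)C=C)C3=O)OCCO2)cc1 | intermediate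
27 | [6-hydroxy-2-methoxy-4-(methoxymethoxy)-3-(3-methylbut-2-en-1-yl)phenyl][2-(4-methoxyphenyl)-1,3-dioxolan-2-yl]methanone | COc1ccc(C2(C(=O)c3c(O)cc(OCOC)c(CC=C(C)C)c3OC)OCCO2)cc1 | intermediate
28 | 1-[4,6-dihydroxy-2-methoxy-3-(3-methylbut-2-en-1-yl)phenyl]-2-(4-methoxyphenyl)ethane-1,2-dione | COc1ccc(C(=O)C(=O)c2c(O)cc(O)c(CC=C(C)C)c2OC)cc1 | intermediate
29 | 1-(7-hydroxy-5-methoxy-2,2-dimethyl-2H-chromen-6-yl)-2-(4-methoxyphenyl)ethane-1,2-dione | COc1ccc(C(=O)C(=O)c2c(O)cc3c(c2OC)C=CC(C)(C)O3)cc1 | target

## Step count and least certain steps

Total step count: 12. Longest linear sequence: 10 steps (steps 1 to 5 and 8 to 12, from 1); the acid arm (steps 6 and 7) joins at step 8.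

**Step 8 (key step).** The C6 aryl anion may be protonated before the acyl transfer, which would stop at the O-aryl ester. The transfer to a carbonyl flanked by a quaternary, doubly oxygenated carbon may be slow, and the product phenoxide may be arylated by a second aryne. The fallback sets out from 5 and 20 and comes back at 23, replacing the aryne by directed metalation and acylation.
- Acid 20 is converted (1,1'-carbonyldiimidazole, then N,O-dimethylhydroxylamine hydrochloride) into the Weinreb amide N-methoxy-2-(4-methoxyphenyl)-N-methyl-1,3-dioxolane-2-carboxamide F1.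
- Carbamate 5 is N-silylated and lithiated as in step 3 (through 8), and the aryllithium is quenched with F1 in place of the chlorosilane. Work-up with aqueous NaHSO4 should give 3-methoxy-2-[2-(4-methoxyphenyl)-1,3-dioxolane-2-carbonyl]-5-{[tri(propan-2-yl)silyl]oxy}phenyl propan-2-ylcarbamate F2.
- TBAF followed by MOMCl exchanges the silyl ether for the MOM ether, giving 3-methoxy-5-(methoxymethoxy)-2-[2-(4-methoxyphenyl)-1,3-dioxolane-2-carbonyl]phenyl propan-2-ylcarbamate F3.
- Et2NH/DBU in MeCN removes the carbamate and gives 23.

**Step 10.** The ortho-dienone 26 may enolise before the Cope shift, which would leave a reverse-prenyl group on C8. The allyl ether may also cleave thermally. The fallback sets out from 23 and comes back at 27, blocking C8 so that no dienone can enolise.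
- Iodination with N-iodosuccinimide in CH2Cl2 is expected ortho to the chelated C7 hydroxyl and should give [2-hydroxy-3-iodo-6-methoxy-4-(methoxymethoxy)phenyl][2-(4-methoxyphenyl)-1,3-dioxolan-2-yl]methanone F4.
- Prenylation as in step 9 gives [3-iodo-6-methoxy-4-(methoxymethoxy)-2-[(3-methylbut-2-en-1-yl)oxy]phenyl][2-(4-methoxyphenyl)-1,3-dioxolan-2-yl]methanone F5.
- Heating as in step 10, now with both ortho positions substituted, should give [2-hydroxy-3-iodo-6-methoxy-4-(methoxymethoxy)-5-(3-methylbut-2-en-1-yl)phenyl][2-(4-methoxyphenyl)-1,3-dioxolan-2-yl]methanone F6.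
- Reductive removal of iodine (Pd(OAc)2, PPh3, HCO2H, Et3N, DMF, 60 °C) gives 27.

**Step 11.** Under acid the freed C8a hydroxyl may add to the protonated prenyl alkene (chroman formation). The ketal may also hydrolyse slowly because the neighbouring carbonyl destabilises the oxocarbenium ion, so that forcing conditions become necessary. The fallback sets out from 27 and comes back at 29, accepting the cyclisation instead of avoiding it.
- Stronger acid (TsOH·H2O, wet toluene, 80 °C) removes both protecting groups and closes the saturated ring onto O8a, the only free hydroxyl next to the prenyl group. This gives 1-(7-hydroxy-5-methoxy-2,2-dimethyl-3,4-dihydro-2H-chromen-6-yl)-2-(4-methoxyphenyl)ethane-1,2-dione F7.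
- DDQ in refluxing 1,4-dioxane dehydrogenates C3–C4 of this electron-rich chroman and gives 29 directly, without passing through 28.

**Step 3.** Lithiation may occur next to the silyl ether, the carbamoyl group may migrate to carbon (anionic Fries shift) if the temperature rises, and the N-silyl group may be lost early. The fallback sets out from 3 and comes back at 10, placing silicon by halogen–metal exchange instead of deprotonation.
- Amine-catalysed ortho-bromination (NBS, catalytic iPr2NH, CH2Cl2, 0 °C) is expected between the hydroxyl and the methoxy group, the other positions being screened by the TIPS ether. It should give 2-bromo-3-methoxy-5-{[tri(propan-2-yl)silyl]oxy}phenol F8.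
- Hexamethyldisilazane converts this into 2-bromo-3-methoxy-5-{[tri(propan-2-yl)silyl]oxy}phenyl trimethylsilyl ether F9.
- n-BuLi at −78 °C effects bromine–lithium exchange and a retro-Brook 1,3-shift of silicon from oxygen to carbon. This gives, after aqueous NH4Cl, 3-methoxy-5-{[tri(propan-2-yl)silyl]oxy}-2-(trimethylsilyl)phenol F10.
- Carbamoylation with 4 and catalytic Et3N gives 10.

## Further compounds

F1 | step 8 | N-methoxy-2-(4-methoxyphenyl)-N-methyl-1,3-dioxolane-2-carboxamide | COc1ccc(C2(C(=O)N(C)OC)OCCO2)cc1
F2 | step 8 | 3-methoxy-2-[2-(4-methoxyphenyl)-1,3-dioxolane-2-carbonyl]-5-{[tri(propan-2-yl)silyl]oxy}phenyl propan-2-ylcarbamate | COc1ccc(C2(C(=O)c3c(OC)cc(O[Si](C(C)C)(C(C)C)C(C)C)cc3OC(=O)NC(C)C)OCCO2)cc1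
F3 | step 8 | 3-methoxy-5-(methoxymethoxy)-2-[2-(4-methoxyphenyl)-1,3-dioxolane-2-carbonyl]phenyl propan-2-ylcarbamate | COc1ccc(C2(C(=O)c3c(OC)cc(OCOC)cc3OC(=O)NC(C)C)OCCO2)cc1
F4 | step 10 | [2-hydroxy-3-iodo-6-methoxy-4-(methoxymethoxy)phenyl][2-(4-methoxyphenyl)-1,3-dioxolan-2-yl]methanone | COc1ccc(C2(C(=O)c3c(O)c(I)c(OCOC)cc3OC)OCCO2)cc1
F5 | step 10 | [3-iodo-6-methoxy-4-(methoxymethoxy)-2-[(3-methylbut-2-en-1-yl)oxy]phenyl][2-(4-methoxyphenyl)-1,3-dioxolan-2-yl]methanone | COc1ccc(C2(C(=O)c3c(OCC=C(C)C)c(I)c(OCOC)cc3OC)OCCO2)cc1
F6 | step 10 | [2-hydroxy-3-iodo-6-methoxy-4-(methoxymethoxy)-5-(3-methylbut-2-en-1-yl)phenyl][2-(4-methoxyphenyl)-1,3-dioxolan-2-yl]methanone | COc1ccc(C2(C(=O)c3c(O)c(I)c(OCOC)c(CC=C(C)C)c3OC)OCCO2)cc1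
F7 | step 11 | 1-(7-hydroxy-5-methoxy-2,2-dimethyl-3,4-dihydro-2H-chromen-6-yl)-2-(4-methoxyphenyl)ethane-1,2-dione | COc1ccc(C(=O)C(=O)c2c(O)cc3c(c2OC)CCC(C)(C)O3)cc1
F8 | step 3 | 2-bromo-3-methoxy-5-{[tri(propan-2-yl)silyl]oxy}phenol | COc1cc(O[Si](C(C)C)(C(C)C)C(C)C)cc(O)c1Br
F9 | step 3 | 2-bromo-3-methoxy-5-{[tri(propan-2-yl)silyl]oxy}phenyl trimethylsilyl ether | COc1cc(O[Si](C(C)C)(C(C)C)C(C)C)cc(O[Si](C)(C)C)c1Br
F10 | step 3 | 3-methoxy-5-{[tri(propan-2-yl)silyl]oxy}-2-(trimethylsilyl)phenol | COc1cc(O[Si](C(C)C)(C(C)C)C(C)C)cc(O)c1[Si](C)(C)C
A1 | alternative 1 | 2-diazo-1-(6,6-dimethyl-5,6-dihydro-4H-pyran-2-yl)ethan-1-one | [N-]=[N+]=CC(=O)C1=CCCC(C)(C)O1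
A2 | alternative 1 | benzyl ethynyl ether | C#COCc1ccccc1
A3 | alternative 1 | 7-(benzyloxy)-2,2-dimethylchroman-5-ol | Oc1cc(OCc2ccccc2)cc2OC(C)(C)CCc12
A4 | alternative 2 | methyl (2E)-3-methoxy-7-methylocta-2,6-dienoate | COC(=O)/C=C(/OC)CCC=C(C)C
A5 | alternative 2 | malonyl dichloride | O=C(Cl)CC(=O)Cl
A6 | alternative 2 | methyl 4,6-dihydroxy-2-methoxy-3-(3-methylbut-2-en-1-yl)benzoate | COC(=O)c1c(O)cc(O)c(CC=C(C)C)c1OC
A7 | alternative 3 | 2,6-dihydroxy-4-(methoxymethoxy)benzaldehyde | COCOc1cc(O)c(C=O)c(O)c1
A8 | alternative 3 | (2-methylprop-1-en-1-yl)boronic acid | CC(C)=CB(O)O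
A9 | alternative 3 | 7-(methoxymethoxy)-2,2-dimethyl-2H-chromen-5-ol | COCOc1cc(O)c2C=CC(C)(C)Oc2c1
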